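**Strategy**

Numbering: cyclohexane ring C1 (CH2), C2–C3 (epoxide, C3 methyl), C4 (OH), C5 (ester), C6 (side chain); side chain C7(=C14H2)–C8–C11. The ring is cut at C5–C6 and C3–C4. An endo Diels–Alder reaction of (3E,5E)-hepta-3,5-dien-1-yne (C6, C1, C2, C3 plus ethynyl C7/C14) with vinylene carbonate (C4, C5) forms both bonds at once and sets the all-cis C6/C5/C4 array; it exploits the cis-1,2-dioxygenated C4–C5 edge of the carbocycle as a cis-enediol. The ethynyl group later becomes the C7 alkenyl carbinol; the C1=C2 alkene is moved to C2=C3 via a C4 ketone, then reduced and epoxidised.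

Key step: step 2

Remark: the C5 ester of the given structure is the (R)-2-methylbutanoate, so (R)-2-methylbutanoic acid is used; cycloadduct 4, diol 5 and acetal 8 are racemic (one enantiomer drawn) and the ring enantiomers are separated as diastereomeric esters in step 4.

**Route**

Step 1
Reactants: 1 (2E,4E)-hexa-2,4-dienal
Product: 2 (3E,5E)-hepta-3,5-dien-1-yne
Conditions: Me3SiCHN2, LiN(iPr)2, THF, −78 °C to rt
Reagents that add atoms: trimethylsilyldiazomethane, C[Si](C)(C)C=[N+]=[N-]
Why: Colvin rearrangement (Seyferth–Gilbert-type homologation): the lithiated diazo compound adds to the aldehyde, Peterson elimination and loss of N2 give an alkylidene carbene whose 1,2-hydrogen shift delivers the terminal alkyne without touching the (E,E)-diene, a variant that suits enals better than the methanolic Ohira–Bestmann protocol.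

Step 2
Reactants: 2 (3E,5E)-hepta-3,5-dien-1-yne; 3 vinylene carbonate
Product: 4 rac-(3aR,4S,7S,7aS)-4-ethynyl-7-methyl-3a,4,7,7a-tetrahydro-1,3-benzodioxol-2-one (all-cis)
Conditions: 3 (5 equiv), BHT (cat.), toluene, 170 °C, sealed tube
Reagents that add atoms: none
Why: Concerted suprafacial [4+2] cycloaddition of the s-cis (E,E)-diene (C6=C1–C2=C3) with the cis-enediol carbonate forms C5–C6 and C3–C4 together; the closest known reaction type is the thermal Diels–Alder reaction of vinylene carbonate with (E,E)-1,4-disubstituted butadienes such as 1,4-diacetoxybutadiene. The cyclohexene ring is closed by intermolecular [4+2] cycloaddition, the dioxolanone ring being carried in intact. C4 and C5 are cis because the dienophile is a cis alkene held in a five-membered ring and adds suprafacially; C6 and the temporary centre C3 follow from the E geometry of both diene termini, and the cis relation of the C6 ethynyl group to the C5 and C4 oxygens follows from the endo transition state in which the carbonate lies under the diene. The step needs endo over exo selectivity and reaction at the diene, not the alkyne; the symmetrical dienophile removes any regiochemical question, the endo preference of vinylene carbonate is well established for this diene class, and an isolated alkyne is not a partner for this weak dienophile. The adduct is racemic and the enantiomers are separated in step 4.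

Step 3
Reactants: 4 rac-(3aR,4S,7S,7aS)-4-ethynyl-7-methyl-3a,4,7,7a-tetrahydro-1,3-benzodioxol-2-one
Product: 5 rac-(1S,2R,3S,6S)-3-ethynyl-6-methylcyclohex-4-ene-1,2-diol (all-cis)
Conditions: K2CO3 (0.2 equiv), MeOH, 0 °C to rt
Reagents that add atoms: none
Why: Base-catalysed methanolysis (transesterification) of the strained five-membered cyclic carbonate releases the cis-diol with no change at any stereocentre, the terminal alkyne and ring alkene being inert.

Step 4
Reactants: 5 rac-(1S,2R,3S,6S)-3-ethynyl-6-methylcyclohex-4-ene-1,2-diol; 6 (R)-2-methylbutanoic acid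
Product: 9 (1R,2S,3S,6S)-6-ethynyl-2-hydroxy-3-methylcyclohex-4-en-1-yl (2R)-2-methylbutanoate, via acid chloride 7 (not isolated), via stannylene acetal 8 (not isolated)
Conditions: 6, (COCl)2, DMF (cat.), CH2Cl2, 0 °C to rt, concentrate; 5, Bu2SnO, toluene, reflux (Dean–Stark); then 7, toluene, 0 °C to rt; chromatographic separation of the two diastereomeric esters
Reagents that add atoms: none
Why: Tin-mediated regioselective acylation: the stannylene acetal of a cis-1,2-diol reacts at its equatorial oxygen, which in the favoured half-chair (slim ethynyl group pseudoaxial, methyl pseudoequatorial, conformer A) is O5 next to C6, and the homochiral (R)-acyl group turns the two ring enantiomers into diastereomers that are separated by chromatography, so this step also fixes the absolute configuration of C5 and C6 (classical resolution).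

Step 5
Reactants: 9 (1R,2S,3S,6S)-6-ethynyl-2-hydroxy-3-methylcyclohex-4-en-1-yl (2R)-2-methylbutanoate
Product: 10 (1R,2S,3S,6S)-6-ethynyl-3-methyl-2-(triethylsilyloxy)cyclohex-4-en-1-yl (2R)-2-methylbutanoate
Conditions: Et3SiOTf, 2,6-lutidine, CH2Cl2, −78 to 0 °C
Reagents that add atoms: triethylsilyl trifluoromethanesulfonate, CC[Si](CC)(CC)OS(=O)(=O)C(F)(F)F
Why: Silylation of the remaining axial, hindered C4 hydroxyl with the reactive silyl triflate at low temperature, where acyl migration from O5 is not expected (silyl ether protection).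

Step 6
Reactants: 10 (1R,2S,3S,6S)-6-ethynyl-3-methyl-2-(triethylsilyloxy)cyclohex-4-en-1-yl (2R)-2-methylbutanoate
Product: 12 (1R,2S,3S,6R)-6-(1-iodoethenyl)-3-methyl-2-(triethylsilyloxy)cyclohex-4-en-1-yl (2R)-2-methylbutanoate, via alkenylborane 11 (not isolated)
Conditions: B-iodo-9-BBN, hexane/CH2Cl2, −20 °C; then AcOH, 0 °C
Reagents that add atoms: B-iodo-9-borabicyclo[3.3.1]nonane, IB1C2CCCC1CCC2
Why: Haloboration–protonolysis: syn addition of B–I across the terminal alkyne puts iodine on the internal carbon C7, and acetic acid cleaves the alkenyl C–B bond to give the 2-iodo-1-alkene, while the ring alkene, the ester and the silyl ether should not react at −20 °C.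

Step 7
Reactants: 13 4-methylpent-3-en-1-ol
Product: 14 4-methylpent-3-enal
Conditions: Dess–Martin periodinane, NaHCO3, CH2Cl2, 0 °C; used at once
Reagents that add atoms: none
Why: Buffered Dess–Martin oxidation gives the β,γ-unsaturated aldehyde under neutral conditions that do not move the alkene into conjugation.

Step 8
Reactants: 12 the 2-iodoalkene; 14 4-methylpent-3-enal
Product: 15 (8S)-allylic alcohol: ring as in 12, C6 now bearing C7(=CH2)–C8H(OH)–CH2–CH=C(CH3)2
Conditions: CrCl2 (4 equiv), NiCl2 (2 mol%), chiral oxazoline–sulfonamide ligand, Et3N, THF, rt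
Reagents that add atoms: none
Why: Nozaki–Hiyama–Kishi coupling: NiCl2-catalysed conversion of the alkenyl iodide into an alkenylchromium species (trivalent chromium) that adds only to the aldehyde, the chiral ligand on chromium selecting the aldehyde face so that the new C8 carbinol should be (8S) under reagent control, with ester, silyl ether and alkenes tolerated.

Step 9
Reactants: 15 the (8S)-allylic alcohol; 16 angelic acid [(Z)-2-methylbut-2-enoic acid]
Product: 18 C8 angelate of 15, via mixed anhydride 17 (not isolated)
Conditions: 16, 2,4,6-trichlorobenzoyl chloride, Et3N, toluene, rt; then 15, toluene, 75 °C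
Reagents that add atoms: none
Why: Yamaguchi esterification of the only free hydroxyl through the mixed anhydride and without DMAP, conditions that acylate hindered secondary alcohols while keeping the (Z) geometry of the angelate and the C8 configuration.

Step 10
Reactants: 18 the C8 angelate
Product: 19 (10R)-10,11-epoxide of 18
Conditions: D-fructose-derived Shi ketone (0.3 equiv), Oxone (2KHSO5·KHSO4·K2SO4), K2CO3, Bu4NHSO4, Na2B4O7 buffer (pH 10.5), MeCN/CH2(OMe)2/H2O, 0 °C
Reagents that add atoms: Oxone (active oxidant potassium peroxymonosulfate, KHSO5), [K+].[O-]S(=O)(=O)OO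
Why: Shi asymmetric epoxidation: the chiral dioxirane reacts fastest with the electron-rich trisubstituted C10=C11 alkene (the cis-disubstituted ring alkene, the 1,1-disubstituted C7=C14 alkene and the angelate are slower), and the spiro transition state of the D-fructose-derived catalyst should give the (10R) epoxide under reagent control.

Step 11
Reactants: 19 the (10R)-epoxide silyl ether
Product: 20 C4 alcohol: 19 without the triethylsilyl group
Conditions: HF·pyridine, pyridine, THF, 0 °C
Reagents that add atoms: none
Why: Buffered fluoride cleavage of the triethylsilyl ether frees the C4 hydroxyl without acid strong enough to open the trisubstituted epoxide and without base that would promote O5-to-O4 acyl migration (desilylation).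

Step 12
Reactants: 20 the C4 alcohol
Product: 22 conjugated enone (C4 ketone, C2=C3 alkene, C1 methylene), via deconjugated ketone 21 (not isolated)
Conditions: Dess–Martin periodinane, NaHCO3, CH2Cl2, 0 °C to rt; then DBU (0.1 equiv), CH2Cl2, 0 °C
Reagents that add atoms: none
Why: Dess–Martin oxidation gives the β,γ-unsaturated ketone 21, whose doubly activated C3–H is removed by DBU and whose dienolate is reprotonated at C1, moving the alkene into conjugation at C2=C3 and erasing the temporary C3 centre; the C5–H is pseudo-equatorial in the half-chair with the C6 side chain equatorial and the acyloxy group axial, hence poorly aligned for enolisation, so C5 should keep its configuration (oxidation then base-mediated alkene conjugation).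

Step 13
Reactants: 22 the conjugated enone
Product: 23 (4S)-allylic alcohol, all-cis at C4/C5/C6
Conditions: NaBH4, CeCl3·7H2O, MeOH, −78 °C
Reagents that add atoms: none
Why: Luche reduction (1,2-selective): hydride should add axially to the C4 carbonyl anti to the axial C5 acyloxy group (Felkin–Anh), as in the reduction of carvone to cis-carveol, giving the equatorial C4 alcohol cis to the C5 and C6 substituents, while esters, epoxide and angelate are not reduced at −78 °C.

Step 14
Reactants: 23 the (4S)-allylic alcohol
Product: 24 target, (2S,3R,4R,5R,6S,8S,10R)-8-angeloyloxy-2,3:10,11-diepoxy-4-hydroxybisabol-7(14)-en-5-yl (2R)-2-methylbutanoate (numbering of the overview)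
Conditions: VO(acac)2 (5 mol%), t-BuOOH (decane), CH2Cl2, 0 °C to rt
Reagents that add atoms: tert-butyl hydroperoxide, CC(C)(C)OO
Why: Vanadium-catalysed hydroxyl-directed epoxidation: the alkoxide-bound peroxo vanadium complex delivers oxygen to the C2=C3 alkene on the face of the allylic C4 hydroxyl, giving the syn epoxy alcohol (2S,3R), while the non-allylic C7=C14 alkene, the angelate and the existing epoxide should remain untouched.

**Compound list**

1 | (2E,4E)-hexa-2,4-dienal (sorbaldehyde) | C/C=C/C=C/C=O | starting material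
2 | (3E,5E)-hepta-3,5-dien-1-yne | C#C/C=C/C=C/C | intermediate
3 | vinylene carbonate (1,3-dioxol-2-one) | O=C1OC=CO1 | starting material
4 | rac-(3aR,4S,7S,7aS)-4-ethynyl-7-methyl-3a,4,7,7a-tetrahydro-1,3-benzodioxol-2-one (all-cis; racemate, enantiomer leading to 24 drawn) | C#C[C@@H]1C=C[C@H](C)[C@@H]2OC(=O)O[C@H]12 | intermediate
5 | rac-(1S,2R,3S,6S)-3-ethynyl-6-methylcyclohex-4-ene-1,2-diol (all-cis; racemate, one enantiomer drawn) | C#C[C@@H]1C=C[C@H](C)[C@H](O)[C@@H]1O | intermediate
6 | (R)-2-methylbutanoic acid | CC[C@@H](C)C(=O)O | starting material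
7 | (R)-2-methylbutanoyl chloride | CC[C@@H](C)C(=O)Cl | intermediate
8 | 2,2-dibutyl-1,3,2-dioxastannolane (stannylene acetal) of diol 5 (racemate, one enantiomer drawn) | C#C[C@@H]1C=C[C@H](C)[C@@H]2O[Sn](CCCC)(CCCC)O[C@H]12 | intermediate
9 | (1R,2S,3S,6S)-6-ethynyl-2-hydroxy-3-methylcyclohex-4-en-1-yl (2R)-2-methylbutanoate | C#C[C@@H]1C=C[C@H](C)[C@H](O)[C@@H]1OC(=O)[C@H](C)CC | intermediate
10 | (1R,2S,3S,6S)-6-ethynyl-3-methyl-2-(triethylsilyloxy)cyclohex-4-en-1-yl (2R)-2-methylbutanoate | C#C[C@@H]1C=C[C@H](C)[C@H](O[Si](CC)(CC)CC)[C@@H]1OC(=O)[C@H](C)CC | intermediate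
11 | (Z)-2-iodoalkenyl-9-BBN adduct of 10 (boron on the terminal carbon, iodine on C7) | I/C(=C\B1C2CCCC1CCC2)[C@@H]3C=C[C@H](C)[C@H](O[Si](CC)(CC)CC)[C@@H]3OC(=O)[C@H](C)CC | intermediate
12 | (1R,2S,3S,6R)-6-(1-iodoethenyl)-3-methyl-2-(triethylsilyloxy)cyclohex-4-en-1-yl (2R)-2-methylbutanoate | C=C(I)[C@@H]1C=C[C@H](C)[C@H](O[Si](CC)(CC)CC)[C@@H]1OC(=O)[C@H](C)CC | intermediate
13 | 4-methylpent-3-en-1-ol | CC(C)=CCCO | starting material
14 | 4-methylpent-3-enal | CC(C)=CCC=O | intermediate
15 | (8S)-allylic alcohol: ring as in 12, C6 bearing C7(=CH2)–C8H(OH)–CH2–CH=C(CH3)2 | C=C([C@H](CC=C(C)C)O)[C@@H]1C=C[C@H](C)[C@H](O[Si](CC)(CC)CC)[C@@H]1OC(=O)[C@H](C)CC | intermediate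
16 | angelic acid, (Z)-2-methylbut-2-enoic acid | C/C=C(/C)C(=O)O | starting material
17 | angelic 2,4,6-trichlorobenzoic mixed anhydride | C/C=C(/C)C(=O)OC(=O)c1c(Cl)cc(Cl)cc1Cl | intermediate
18 | C8 angelate of 15 | C=C([C@H](CC=C(C)C)OC(=O)/C(C)=C\C)[C@@H]1C=C[C@H](C)[C@H](O[Si](CC)(CC)CC)[C@@H]1OC(=O)[C@H](C)CC | intermediate
19 | (10R)-10,11-epoxide of 18 | C=C([C@H](C[C@H]1OC1(C)C)OC(=O)/C(C)=C\C)[C@@H]1C=C[C@H](C)[C@H](O[Si](CC)(CC)CC)[C@@H]1OC(=O)[C@H](C)CC | intermediate
20 | C4 alcohol (19 without the silyl group; C1=C2 alkene, all-cis C3 methyl/C4 OH/C5 ester/C6 side chain) | C=C([C@H](C[C@H]1OC1(C)C)OC(=O)/C(C)=C\C)[C@@H]1C=C[C@H](C)[C@H](O)[C@@H]1OC(=O)[C@H](C)CC | intermediate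
21 | β,γ-unsaturated C4 ketone (C1=C2 alkene, C3–H retained) | C=C([C@H](C[C@H]1OC1(C)C)OC(=O)/C(C)=C\C)[C@@H]1C=C[C@H](C)C(=O)[C@@H]1OC(=O)[C@H](C)CC | intermediate
22 | conjugated enone (C4 ketone, C2=C3 alkene, C5 ester and C6 side chain cis) | C=C([C@H](C[C@H]1OC1(C)C)OC(=O)/C(C)=C\C)[C@@H]1CC=C(C)C(=O)[C@@H]1OC(=O)[C@H](C)CC | intermediate
23 | (4S)-allylic alcohol, C4 OH/C5 ester/C6 side chain all-cis | C=C([C@H](C[C@H]1OC1(C)C)OC(=O)/C(C)=C\C)[C@@H]1CC=C(C)[C@H](O)[C@@H]1OC(=O)[C@H](C)CC | intermediate
24 | (2S,3R,4R,5R,6S,8S,10R)-8-angeloyloxy-2,3:10,11-diepoxy-4-hydroxybisabol-7(14)-en-5-yl (2R)-2-methylbutanoate | C=C([C@H](C[C@H]1OC1(C)C)OC(=O)/C(C)=C\C)[C@@H]1C[C@@H]2O[C@]2(C)[C@H](O)[C@@H]1OC(=O)[C@H](C)CC | target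

**Step count and risks**

Total steps: 14. Longest linear sequence: 13 (steps 1–6 and 8–14; step 7 makes aldehyde 14 in one step).

Steps most likely to fail:

1. Step 2 (key cycloaddition). Vinylene carbonate is a weak dienophile, so conversion may be low while the volatile conjugated dienyne oligomerises at 170 °C, and endo selectivity may erode at that temperature. Fallback, setting out from 3 and returning at 5: the alkyne is installed after the cycloaddition. Commercial (2E,4E)-hexa-2,4-dien-1-ol is silylated (TBSCl, imidazole) to the thermally robust diene tert-butyl[(2E,4E)-hexa-2,4-dien-1-yloxy]dimethylsilane F1. F1 undergoes the same endo Diels–Alder reaction with 3 to give the all-cis carbonate F2. HF·pyridine frees the primary alcohol F3 and Dess–Martin oxidation gives the aldehyde F4. Seyferth–Gilbert homologation with the Ohira–Bestmann reagent (K2CO3, MeOH, 0 °C), which also methanolyses the carbonate, then delivers diol 5.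

2. Step 4 (regioselective acylation and resolution). Discrimination between the two cis hydroxyls may be incomplete (ester at O4, diester, or acyl migration), which would also blur the separation of the diastereomers. Fallback, setting out from 5 and returning at 9: regiocontrol by orthoester hydrolysis instead of tin activation. Diol 5 with HC(OMe)3 and camphorsulfonic acid gives the cyclic orthoformate F5. Mild aqueous acid opens it to the axial O4 formate F6 (axial ester, equatorial hydroxyl). O5 is then esterified with 6 (diisopropylcarbodiimide, DMAP cat.) to the formate ester F7, and the diastereomers are separated at this stage. The formate is removed with KHCO3 in aqueous methanol to give 9.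

3. Step 8 (C8 stereocontrol). Catalyst control may be weak when the chiral chromium complex meets the hindered, chiral alkenyl iodide (mismatched double stereodifferentiation). Fallback, setting out from 12 and returning at 15: the coupling of 12 with 14 is run without the chiral ligand, giving 15 together with its C8 epimer F8. Dess–Martin oxidation of the mixture gives the single enone F9. Reagent-controlled reduction with the (R)-B-methyl oxazaborolidine (CBS) catalyst and catecholborane at −78 °C then returns (8S)-15.

Further compounds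
F1 | step 2 | tert-butyl[(2E,4E)-hexa-2,4-dien-1-yloxy]dimethylsilane | C/C=C/C=C/CO[Si](C)(C)C(C)(C)C
F2 | step 2 | rac all-cis 4-[(tert-butyldimethylsilyloxy)methyl]-7-methyl-3a,4,7,7a-tetrahydro-1,3-benzodioxol-2-one | CC(C)(C)[Si](C)(C)OC[C@@H]1C=C[C@H](C)[C@@H]2OC(=O)O[C@H]12
F3 | step 2 | rac all-cis 4-(hydroxymethyl)-7-methyl-3a,4,7,7a-tetrahydro-1,3-benzodioxol-2-one | OC[C@@H]1C=C[C@H](C)[C@@H]2OC(=O)O[C@H]12
F4 | step 2 | rac all-cis 7-methyl-2-oxo-3a,4,7,7a-tetrahydro-1,3-benzodioxole-4-carbaldehyde | O=C[C@@H]1C=C[C@H](C)[C@@H]2OC(=O)O[C@H]12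
F5 | step 4 | rac all-cis 4-ethynyl-2-methoxy-7-methyl-3a,4,7,7a-tetrahydro-1,3-benzodioxole (cyclic orthoformate of 5) | C#C[C@@H]1C=C[C@H](C)[C@@H]2OC(OC)O[C@H]12
F6 | step 4 | rac all-cis 5-ethynyl-6-hydroxy-2-methylcyclohex-3-en-1-yl formate (O4 formate of 5) | C#C[C@@H]1C=C[C@H](C)[C@H](OC=O)[C@@H]1O
F7 | step 4 | O4 formate of 9: (1R,2S,3S,6S)-6-ethynyl-2-(formyloxy)-3-methylcyclohex-4-en-1-yl (2R)-2-methylbutanoate | C#C[C@@H]1C=C[C@H](C)[C@H](OC=O)[C@@H]1OC(=O)[C@H](C)CC
F8 | step 8 | (8R)-epimer of 15 | C=C([C@@H](CC=C(C)C)O)[C@@H]1C=C[C@H](C)[C@H](O[Si](CC)(CC)CC)[C@@H]1OC(=O)[C@H](C)CC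
F9 | step 8 | C8 ketone from 15 (C7 methylene enone) | C=C(C(=O)CC=C(C)C)[C@@H]1C=C[C@H](C)[C@H](O[Si](CC)(CC)CC)[C@@H]1OC(=O)[C@H](C)CC
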